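The grey run was still climbing at its last readings, from 32.7% at 15.0 min to 40.9% at 20.0 min, so I did not treat that run as finished when I reckoned these flasks.

| setting | ochre | blue | grey | green | Friday's | Monday's | Wednesday's | Thursday's | Tuesday's | Sunday's |
|---|---|---|---|---|---|---|---|---|---|---|
| starting material | 0.30 M | 0.30 M | 0.30 M | 0.30 M | 0.30 M (fed, over 6.0 min) | 0.30 M (fed, over 1.5 min) | 0.30 M (in portions, 4, over 6.0 min) | 0.30 M (fed, over 6.0 min) | 0.30 M | 0.30 M |
| second substrate | 1 equiv | 1 equiv | 1 equiv | 1 equiv | 1.00 equiv | 1.00 equiv | 1.00 equiv | 1.00 equiv | 1.00 equiv | 1.00 equiv |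
| capture agent | 0.015 M | 0.015 M | 0.015 M | 0.022 M | 0.0150 M | 0.0150 M | 0.0150 M | 0.0150 M | 0.0150 M | 0.0150 M |
| free catalyst | 2.1 mol% | 1.4 mol% | 3.2 mol% | 2.1 mol% | 2.1 mol% | 2.1 mol% | 2.1 mol% | 2.1 mol% | 2.1 mol% | 2.1 mol% |
| temperature | 45 °C | 60 °C | 45 °C | 60 °C |  | 60 °C | 60 °C | 60 °C | 60 °C |  |
| remark | run made earlier | run made earlier | run made earlier | run made earlier | the addition at 20 °C, then warmed to 60 °C; the feed brings no volume worth counting | all else is in the flask from the start; the feed brings no volume worth counting | first portion at the start, last at 6.0 min | all else is in the flask from the start; the feed brings no volume worth counting | everything together at the start | everything together at the start at 20 °C, warmed to 60 °C at 6.0 min |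
| time |  |  |  |  | 10 min | 10 min | 10 min | 10 min | 10 min | 10 min |

| run | time / min | target / % |
|---|---|---|
| ochre | 1.00 | 1.8 |
| ochre | 2.00 | 3.3 |
| ochre | 3.00 | 4.5 |
| ochre | 6.00 | 9.1 |
| ochre | 12.0 | 18.5 |
| blue | 0.833 | 2.0 |
| blue | 1.50 | 3.4 |
| blue | 3.00 | 7.7 |
| blue | 5.00 | 13.3 |
| blue | 10.0 | 24.0 |
| grey | 2.00 | 4.7 |
| grey | 5.00 | 12.3 |
| grey | 10.0 | 22.9 |
| grey | 15.0 | 32.7 |
| grey | 20.0 | 40.9 |
| green | 0.833 | 3.8 |
| green | 1.50 | 6.1 |
| green | 3.00 | 13.0 |
| green | 5.00 | 19.5 |
| green | 10.0 | 32.6 |

(each reading ± 0.5 percentage points)

- the earlier runs were read with a standard deviation of 0.5 percentage points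

- the flask that comes out highest in amount of target, in percent of the starting material charged, or "all alike" when all lie within 1.5 percentage points (Friday's / Monday's / Wednesday's / Thursday's / Tuesday's / Sunday's / all alike)
- target at the end, in percent of the starting material charged, Friday's
- target at the end, in percent of the starting material charged, Monday's
- target at the end, in percent of the starting material charged, Wednesday's
- target at the end, in percent of the starting material charged, Thursday's
- target at the end, in percent of the starting material charged, Tuesday's
- target at the end, in percent of the starting material charged, Sunday's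

I kept books on the starting material charged, using one rate. The constant −ln(fraction unconverted)/time for grey, divided by that for ochre, came to 1.54, against a loading ratio of 1.52, so I scaled in proportion to catalyst. The blue reading of 24.0% at 10.0 min then gave k, the pseudo-first-order constant of starting material at 60 °C and 2.1 mol%, as 0.0412 /min. From it I carried L, the half-life of starting material at that temperature and loading, ln(2)/k, 16.8 min.

The ledger had two entries, starting material still standing and target, since target was the product the earlier runs reported. For Tuesday's I booked 66.3% standing and 33.7% to target. With a first-order rate at constant k, a steady feed integrates in closed form: the share of the whole charge standing when the feed stops, S, is the fraction a batch charge would lose in the feed time, divided by k times that time. For Thursday's I reckoned S as 88.6%, and after the remaining time I booked 75.2% standing and 24.8% to target. Wednesday's 4 evenly spaced portions spend the same mean time in the flask, 7.00 min, so I booked them like Thursday's. For Monday's I booked 68.3% standing and 31.7% to target. This put Tuesday's ahead of Monday's by 2.0 points, more than the margin. For Sunday's and Friday's I counted the cold stage as nothing, which booked 15.2% to target.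

The forecast named Tuesday's: “Dosing only delays the reaction here, so Tuesday's is highest.” It gave 16% for Friday's, 31.6% for Monday's, 24.6% for Wednesday's, 24.8% for Thursday's, 33.6% for Tuesday's and 16.8% for Sunday's. Its figures for Friday's and Sunday's stood higher than my 15.2%.

The flasks gave Tuesday's as highest, with 17.0% for Friday's, 33.4% for Monday's, 27.5% for Wednesday's, 27.6% for Thursday's, 34.9% for Tuesday's and 17.1% for Sunday's.

    second substrate + free catalyst ⇌ catalyst intermediate B (K = 15.0 /M, k = 5.40 /M/s, Ea = 36.0 kJ/mol, ΔH = −43.0 kJ/mol)
    catalyst intermediate A → free catalyst + target (k = 0.170 /s, Ea = 91.0 kJ/mol)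
    catalyst intermediate B → free catalyst + second product (k = 5.00 /s, Ea = 75.0 kJ/mol)
    catalyst intermediate A + capture agent → trapped intermediate (k = 0.130 /M/s, Ea = 55.0 kJ/mol)
    starting material + free catalyst ⇌ catalyst intermediate A (K = 1.20 /M, k = 1.10 /M/s, Ea = 68.0 kJ/mol, ΔH = −59.0 kJ/mol)
    target → over-reaction product (k = 1.50 × 10⁻⁴ /s, Ea = 111 kJ/mol)
    (constants at 60 °C)

Tuesday's had not come to rest at 10.0 min: 62.7% of its starting material stood there, against the 66.3% I had booked, with 34.9% in target and 1.73% in over-reaction product, an entry I had not opened. At 100 min its target reached 48.7%. Counted from the warming at 6.0 min, L booked 24.6% of starting material standing in Friday's at 40 min, and that flask held 23.8%, with 62.2% in target and 13.1% in over-reaction product. At 100 min Friday's held 2.89% starting material, 50.8% target and 45.3% over-reaction product.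

The readings come from a simulation from invented constants.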